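**Plan**

- Retrosynthesis: the two phenol protecting groups and the C4 carbinol are taken back to a 2,6-cis-oxan-4-one; the oxane ring is then cut at C2–C3 and at O1–C6 in one retro oxa-Diels–Alder step, giving vanillin acetate and a 2-silyloxydiene.
- Feature that allows this: in the oxane ring, O1–C2(aryl) is a latent aldehyde C=O and C3–C4(O)–C5–C6 is a latent 2-oxygenated butadiene; the 1,3-relation of O1 and the C4 oxygen gives the matching polarity (nucleophilic C3, electrophilic C2).
- Forward: the diene arm is built linearly from methyl dihydroferulate (silylation, partial reduction, Wittig, enol silylation); the oxane, the only ring formed, arises in the cycloaddition.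
- Helpers: the acetyl group on the vanillin phenol raises the electrophilicity of the aldehyde, and the silyl enol ether carries C4 at the ketone level; a reduction and one methanolysis take them out.
- Stereochemistry: C2 and C6 (cis, 2S,6S) come from the catalyst-controlled endo cycloaddition; C4 (4S, axial OH) comes from equatorial hydride delivery to the diequatorial chair.

Key step: step 5

Remark (assumption): the sense of induction known for this catalyst family with other aldehydes is assumed to hold for the aryl aldehyde, so the (1S,2R) ligand is chosen; the (1R,2S) complex would be used if the sense proved opposite.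
Catalyst notation: CrCl(L) is the trivalent chromium chloride complex in which L (C27H29NO2) is the doubly deprotonated Schiff base of (1S,2R)-1-aminoindan-2-ol and 3-(1-adamantyl)-2-hydroxy-5-methylbenzaldehyde.

**Step 1**
Reactants: 1 methyl 3-(4-hydroxy-3-methoxyphenyl)propanoate
Product: 2 methyl 3-[4-(tert-butyldimethylsilyloxy)-3-methoxyphenyl]propanoate
Conditions: TBSCl, imidazole, DMF, rt
Reagents that add atoms: tert-butyldimethylsilyl chloride, CC(C)(C)[Si](C)(C)Cl
Why: Imidazole-promoted silyl ether formation at the phenol, the only acidic OH, with the ester inert.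

**Step 2**
Reactants: 2 methyl 3-[4-(tert-butyldimethylsilyloxy)-3-methoxyphenyl]propanoate
Product: 4 3-[4-(tert-butyldimethylsilyloxy)-3-methoxyphenyl]propanal, via aluminium hemiacetal 3 (not isolated)
Conditions: i-Bu2AlH (1.1 equiv), CH2Cl2, −78 °C; then MeOH, aq. KNaC4H4O6
Reagents that add atoms: none
Why: Partial ester reduction with i-Bu2AlH, in which the tetrahedral aluminium hemiacetal 3 should persist at −78 °C and release the aldehyde only on aqueous work-up, the aryl silyl ether being untouched.

**Step 3**
Reactants: 4 3-[4-(tert-butyldimethylsilyloxy)-3-methoxyphenyl]propanal; 5 1-(triphenylphosphoranylidene)propan-2-one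
Product: 6 (3E)-6-[4-(tert-butyldimethylsilyloxy)-3-methoxyphenyl]hex-3-en-2-one
Conditions: toluene, 80 °C
Reagents that add atoms: none
Why: Wittig olefination with a stabilised acyl ylide, which should give the (E)-enone selectively; no stereocentre is formed.

**Step 4**
Reactants: 6 (3E)-6-[4-(tert-butyldimethylsilyloxy)-3-methoxyphenyl]hex-3-en-2-one
Product: 7 tert-butyl{2-methoxy-4-[(3E)-5-(triethylsilyloxy)hexa-3,5-dien-1-yl]phenoxy}dimethylsilane
Conditions: Et3SiOTf, Et3N, Et2O, −78 → 0 °C; filtration through Et3N-deactivated SiO2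
Reagents that add atoms: triethylsilyl trifluoromethanesulfonate, CC[Si](CC)(CC)OS(=O)(=O)C(F)(F)F
Why: Soft enolisation of the methyl ketone (silyl triflate and amine) on its CH3 side, the kinetically preferred site, should give the cross-conjugated 2-silyloxydiene with the (E)-alkene intact (silyl dienol ether formation).

**Step 5**
Reactants: 7 tert-butyl{2-methoxy-4-[(3E)-5-(triethylsilyloxy)hexa-3,5-dien-1-yl]phenoxy}dimethylsilane; 8 4-formyl-2-methoxyphenyl acetate (vanillin acetate)
Product: 10 4-{(2S,6S)-6-[2-(4-(tert-butyldimethylsilyloxy)-3-methoxyphenyl)ethyl]-4-oxotetrahydro-2H-pyran-2-yl}-2-methoxyphenyl acetate, via silyl enol ether cycloadduct 9 (not isolated)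
Conditions: CrCl(L) (5 mol %, L = C27H29NO2 as defined above), 4 Å MS, acetone (minimal), rt, 48 h; then TFA, CH2Cl2/H2O, 0 °C
Reagents that add atoms: none
Why: The trivalent chromium centre binds the formyl oxygen of 8; the nucleophilic CH2 terminus of the silyl enol ether half of 7 then attacks the carbonyl carbon (C3–C2 bond) while the carbonyl oxygen closes on the far alkene terminus (O1–C6 bond) in a concerted, asynchronous [4+2] event, after which TFA hydrolyses the silyl enol ether 9 to ketone 10. The closest known reaction type is the enantioselective hetero-Diels–Alder reaction of 2-silyloxydienes with aldehydes under tridentate Schiff base chromium chloride catalysis. The oxane ring closes by intermolecular [4+2] cycloaddition, with four atoms (C3 to C6) from the diene and two (C2 and O1) from the aldehyde, not by a separate cyclisation. C2 is set by the catalyst, whose adamantyl and indane groups should leave the Si face of the bound aldehyde open to the diene (2S), and C6 is set relative to C2 by the endo transition state together with the (E)-geometry of the diene, so that the aryl and arylethyl groups end up cis (6S). The step needs regioselectivity, endo selectivity and aldehyde-face selectivity: the first follows from the C4 silyloxy group, which polarises the diene toward its CH2 terminus, the other two from the catalyst, and the acetyl group on the phenol of 8 makes the aldehyde more electrophilic than free or silylated vanillin.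

**Step 6**
Reactants: 10 4-{(2S,6S)-6-[2-(4-(tert-butyldimethylsilyloxy)-3-methoxyphenyl)ethyl]-4-oxotetrahydro-2H-pyran-2-yl}-2-methoxyphenyl acetate
Product: 11 4-{(2S,4S,6S)-6-[2-(4-(tert-butyldimethylsilyloxy)-3-methoxyphenyl)ethyl]-4-hydroxytetrahydro-2H-pyran-2-yl}-2-methoxyphenyl acetate
Conditions: LiBH(s-Bu)3 (1.2 equiv), THF, −78 °C; then sat. aq. NH4Cl
Reagents that add atoms: none
Why: Diastereoselective ketone reduction with a bulky trialkylborohydride, which should attack the 2,6-diequatorial chair along the equatorial trajectory and so place the new hydroxyl axial (4S, trans to both ring substituents), while the hindered hydride is expected to leave the aryl acetate alone at −78 °C.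

**Step 7**
Reactants: 11 4-{(2S,4S,6S)-6-[2-(4-(tert-butyldimethylsilyloxy)-3-methoxyphenyl)ethyl]-4-hydroxytetrahydro-2H-pyran-2-yl}-2-methoxyphenyl acetate
Product: 12 (2S,4S,6S)-2-(4-hydroxy-3-methoxyphenyl)-6-[2-(4-hydroxy-3-methoxyphenyl)ethyl]tetrahydro-2H-pyran-4-ol
Conditions: K2CO3, MeOH, 0 °C → rt; then aq. NH4Cl
Reagents that add atoms: none
Why: Base-mediated methanolysis should cleave the aryl acetate (transesterification) and the phenolic silyl ether together, both helped by the phenoxide leaving group, without touching the secondary alcohol or any stereocentre.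

**Compound list**

1 | methyl 3-(4-hydroxy-3-methoxyphenyl)propanoate (methyl dihydroferulate) | COC(=O)CCc1ccc(O)c(OC)c1 | starting material
2 | methyl 3-[4-(tert-butyldimethylsilyloxy)-3-methoxyphenyl]propanoate | COC(=O)CCc1ccc(O[Si](C)(C)C(C)(C)C)c(OC)c1 | intermediate
3 | {3-[4-(tert-butyldimethylsilyloxy)-3-methoxyphenyl]-1-methoxypropoxy}bis(2-methylpropyl)alumane (aluminium hemiacetal, not isolated) | COC(CCc1ccc(O[Si](C)(C)C(C)(C)C)c(OC)c1)O[Al](CC(C)C)CC(C)C | intermediate
4 | 3-[4-(tert-butyldimethylsilyloxy)-3-methoxyphenyl]propanal | O=CCCc1ccc(O[Si](C)(C)C(C)(C)C)c(OC)c1 | intermediate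
5 | 1-(triphenylphosphoranylidene)propan-2-one | CC(=O)C=P(c1ccccc1)(c1ccccc1)c1ccccc1 | starting material
6 | (3E)-6-[4-(tert-butyldimethylsilyloxy)-3-methoxyphenyl]hex-3-en-2-one | CC(=O)/C=C/CCc1ccc(O[Si](C)(C)C(C)(C)C)c(OC)c1 | intermediate
7 | tert-butyl{2-methoxy-4-[(3E)-5-(triethylsilyloxy)hexa-3,5-dien-1-yl]phenoxy}dimethylsilane | C=C(O[Si](CC)(CC)CC)/C=C/CCc1ccc(O[Si](C)(C)C(C)(C)C)c(OC)c1 | intermediate
8 | 4-formyl-2-methoxyphenyl acetate (vanillin acetate) | CC(=O)Oc1ccc(C=O)cc1OC | starting material
9 | 4-{(2S,6S)-6-[2-(4-(tert-butyldimethylsilyloxy)-3-methoxyphenyl)ethyl]-4-(triethylsilyloxy)-3,6-dihydro-2H-pyran-2-yl}-2-methoxyphenyl acetate (cycloadduct, not isolated) | COc1cc(CC[C@H]2C=C(O[Si](CC)(CC)CC)C[C@@H](c3ccc(OC(C)=O)c(OC)c3)O2)ccc1O[Si](C)(C)C(C)(C)C | intermediate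
10 | 4-{(2S,6S)-6-[2-(4-(tert-butyldimethylsilyloxy)-3-methoxyphenyl)ethyl]-4-oxotetrahydro-2H-pyran-2-yl}-2-methoxyphenyl acetate | COc1cc(CC[C@H]2CC(=O)C[C@@H](c3ccc(OC(C)=O)c(OC)c3)O2)ccc1O[Si](C)(C)C(C)(C)C | intermediate
11 | 4-{(2S,4S,6S)-6-[2-(4-(tert-butyldimethylsilyloxy)-3-methoxyphenyl)ethyl]-4-hydroxytetrahydro-2H-pyran-2-yl}-2-methoxyphenyl acetate | COc1cc(CC[C@H]2C[C@H](O)C[C@@H](c3ccc(OC(C)=O)c(OC)c3)O2)ccc1O[Si](C)(C)C(C)(C)C | intermediate
12 | (2S,4S,6S)-2-(4-hydroxy-3-methoxyphenyl)-6-[2-(4-hydroxy-3-methoxyphenyl)ethyl]tetrahydro-2H-pyran-4-ol | COc1cc(CC[C@H]2C[C@H](O)C[C@@H](c3ccc(O)c(OC)c3)O2)ccc1O | target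

**Totals**

Total step count: 7. Longest linear sequence: 7 steps (1 → 12); vanillin acetate 8 enters at step 5.

**Steps most likely to fail**

1. Step 5. The aryl aldehyde may cycloadd slowly, and the endo or facial selectivity may be eroded, so that the ketone forms in low enantiomeric purity or as a cis/trans mixture. The fallback sets out from enone 6 (with aldehyde 8) and comes back at ketone 10; it replaces the cycloaddition by a boron aldol reaction followed by a separate ring closure. Enone 6 would be enolised on its methyl side with Ipc2BCl (the enantiomer that leads to the S carbinol) and Et3N in Et2O at −78 °C and added to 8, which should give 4-[(1S,4E)-1-hydroxy-7-[4-(tert-butyldimethylsilyloxy)-3-methoxyphenyl]-3-oxohept-4-en-1-yl]-2-methoxyphenyl acetate F1. A 6-endo-trig oxa-Michael closure of F1 under equilibrating conditions (sulfonic acid resin Amberlyst 15, CH2Cl2, rt) should then give the thermodynamically favoured 2,6-cis ketone 10.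

2. Step 6. Hydride delivery may show poor facial selectivity, giving the equatorial alcohol alongside the axial one, and the hydride may also attack the aryl acetate. The fallback sets out from ketone 10 and comes back at target 12; it accepts the wrong C4 configuration and inverts it. Reduction with NaBH4 (MeOH/CH2Cl2, −40 °C; axial attack by the small hydride) should give the all-cis 4-{(2S,4R,6S)-6-[2-(4-(tert-butyldimethylsilyloxy)-3-methoxyphenyl)ethyl]-4-hydroxytetrahydro-2H-pyran-2-yl}-2-methoxyphenyl acetate F2. Mitsunobu inversion (4-nitrobenzoic acid, PPh3, DIAD, THF, 0 °C → rt) should give (2S,4S,6S)-2-(4-acetoxy-3-methoxyphenyl)-6-{2-[4-(tert-butyldimethylsilyloxy)-3-methoxyphenyl]ethyl}tetrahydro-2H-pyran-4-yl 4-nitrobenzoate F3. Methanolysis as in step 7 (K2CO3, MeOH) should then remove the nitrobenzoate, the acetate and the silyl ether together and give 12.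

3. Step 2. The reduction may run past the aldehyde stage to the alcohol or stop short of full conversion, leaving mixtures that are hard to separate. The fallback sets out from ester 2 and comes back at aldehyde 4; it replaces the partial reduction by a full reduction and a re-oxidation. Excess i-Bu2AlH (2.5 equiv, CH2Cl2, −78 → 0 °C) should give 3-[4-(tert-butyldimethylsilyloxy)-3-methoxyphenyl]propan-1-ol F4, and a Parikh–Doering oxidation (SO3·pyridine, DMSO, Et3N, CH2Cl2, 0 °C) should then give aldehyde 4.

**Further compounds**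

F1 | step 5 | 4-[(1S,4E)-1-hydroxy-7-[4-(tert-butyldimethylsilyloxy)-3-methoxyphenyl]-3-oxohept-4-en-1-yl]-2-methoxyphenyl acetate | CC(=O)Oc1ccc([C@@H](O)CC(=O)/C=C/CCc2ccc(O[Si](C)(C)C(C)(C)C)c(OC)c2)cc1OC
F2 | step 6 | 4-{(2S,4R,6S)-6-[2-(4-(tert-butyldimethylsilyloxy)-3-methoxyphenyl)ethyl]-4-hydroxytetrahydro-2H-pyran-2-yl}-2-methoxyphenyl acetate | COc1cc(CC[C@H]2C[C@@H](O)C[C@@H](c3ccc(OC(C)=O)c(OC)c3)O2)ccc1O[Si](C)(C)C(C)(C)C
F3 | step 6 | (2S,4S,6S)-2-(4-acetoxy-3-methoxyphenyl)-6-{2-[4-(tert-butyldimethylsilyloxy)-3-methoxyphenyl]ethyl}tetrahydro-2H-pyran-4-yl 4-nitrobenzoate | COc1cc(CC[C@H]2C[C@H](OC(=O)c4ccc(cc4)[N+](=O)[O-])C[C@@H](c3ccc(OC(C)=O)c(OC)c3)O2)ccc1O[Si](C)(C)C(C)(C)C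
F4 | step 2 | 3-[4-(tert-butyldimethylsilyloxy)-3-methoxyphenyl]propan-1-ol | OCCCc1ccc(O[Si](C)(C)C(C)(C)C)c(OC)c1
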